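**Retrosynthetic overview**
1. The target is two (2S,4R)-flavan-4-yl units joined through one ether oxygen. The last disconnection cuts C4–O of the 5-hydroxy unit and, in the same operation, its ring C. Ring C is traced back to a seven-membered 4-diazo-1-benzoxepin-5-one (photo-Wolff ring contraction, then loss of the extruded carbon as CO).
2. Enabling feature: the free O5–H on ring A lies peri to C4 of ring C. It catches the exocyclic ketene carbon as a five-membered lactone (O5–CO–C4–C4a–C5). It then becomes the carbonyl of the o-quinone methide C5(=O)–C4a=C4, which accepts the alcohol of the other unit.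
3. Both units come from one aryl ether, and a Mitsunobu inversion sets C2 and C2'. Cleavage of its alkene gives the three-carbon aldehyde for the trimethoxy unit. Hydroboration and oxidation give the four-carbon acid for the oxepinone.
4. Order of ring formation: ring F of the trimethoxy unit (Friedel–Crafts hydroxyalkylation), then the oxepinone ring (Friedel–Crafts acylation), then the temporary lactone ring and ring C (key step).

Key step: step 9

Assumption: (1R)-1-phenylbut-3-en-1-ol is bought enantiopure (a Keck or Brown allylation of benzaldehyde also gives it). Chromans carry flavan numbering, primed atoms and rings D, E, F belong to the trimethoxy unit, and 12 to 16 carry 1-benzoxepine numbering.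

**Step 1**
Reactants: 1 3,4,5-trimethoxyphenol; 2 (1R)-1-phenylbut-3-en-1-ol
Product: 3 5-{[(1S)-1-phenylbut-3-en-1-yl]oxy}-1,2,3-trimethoxybenzene
Conditions: PPh3, DIAD, toluene, 0 °C to rt
Reagents that add atoms: none
Why: Mitsunobu etherification: the phenol attacks the alkoxyphosphonium ion of the secondary benzylic alcohol in an SN2 process, so (R)-2 should give the (S)-ether with inversion, which fixes the centre that becomes C2 in one unit and C2' in the other.

**Step 2**
Reactants: 3 5-{[(1S)-1-phenylbut-3-en-1-yl]oxy}-1,2,3-trimethoxybenzene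
Product: 5 (3S)-3-phenyl-3-(3,4,5-trimethoxyphenoxy)propanal, via diol 4 (not isolated)
Conditions: OsO4 (2 mol %), NaIO4, 2,6-lutidine, 1,4-dioxane–H2O, rt
Reagents that add atoms: sodium periodate, [Na+].[O-]I(=O)(=O)=O (terminal source of the new O atoms, handed on by OsO4, O=[Os](=O)(=O)=O)
Why: Lemieux–Johnson oxidation: OsO4 dihydroxylates the only alkene and NaIO4 cleaves diol 4 in the same flask, the lutidine-buffered medium being mild enough to spare the tetraoxygenated ring and to hold back β-elimination of the aryloxide, and the stereocentre is not involved.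

**Step 3**
Reactants: 5 (3S)-3-phenyl-3-(3,4,5-trimethoxyphenoxy)propanal
Product: 6 (2S,4R)-5,6,7-trimethoxy-2-phenylchroman-4-ol (2,4-trans)
Conditions: Sc(OTf)3 (5 mol %), THF–H2O 9:1, 0 °C to rt
Reagents that add atoms: none
Why: Intramolecular Friedel–Crafts hydroxyalkylation (6-exo-trig): the ring position ortho to the ether oxygen and para to a methoxy group attacks the Sc(OTf)3-activated aldehyde, and because water keeps ionisation of the very electron-rich benzylic alcohol reversible, C4' should settle as R with the OH pseudo-axial and trans to the equatorial 2'-phenyl group, the arrangement that avoids peri strain with 5'-OMe and that axial attack on the half-chair cation also delivers.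

**Step 4**
Reactants: 3 5-{[(1S)-1-phenylbut-3-en-1-yl]oxy}-1,2,3-trimethoxybenzene
Product: 8 (4S)-4-phenyl-4-(3,4,5-trimethoxyphenoxy)butan-1-ol, via B-alkyl-9-BBN 7 (not isolated)
Conditions: 9-BBN, THF, 0 °C to rt; then NaOH, H2O2, 0 °C
Reagents that add atoms: hydrogen peroxide, OO; 9-borabicyclo[3.3.1]nonane, B1C2CCCC1CCC2 (its boron and carbon atoms stay only in 7)
Why: Brown hydroboration–oxidation: 9-BBN places boron on the terminal carbon for steric reasons and alkaline H2O2 replaces it by OH through migration from boron to oxygen, while the aryl ethers and the stereocentre are inert.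

**Step 5**
Reactants: 8 (4S)-4-phenyl-4-(3,4,5-trimethoxyphenoxy)butan-1-ol
Product: 10 (4S)-4-phenyl-4-(3,4,5-trimethoxyphenoxy)butanoic acid, via aldehyde 9 (not isolated)
Conditions: TEMPO (20 mol %), PhI(OAc)2 (2.2 equiv), MeCN–H2O 1:1, rt
Reagents that add atoms: water, O
Why: TEMPO-catalysed oxidation with PhI(OAc)2 as terminal oxidant: the oxoammonium ion oxidises the primary alcohol to aldehyde 9 and its hydrate to the acid near neutral pH, conditions under which alkyl aryl ethers and the benzylic C–O bond persist.

**Step 6**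
Reactants: 10 (4S)-4-phenyl-4-(3,4,5-trimethoxyphenoxy)butanoic acid
Product: 12 (2S)-6,7,8-trimethoxy-2-phenyl-3,4-dihydro-1-benzoxepin-5(2H)-one, via mixed anhydride 11 (not isolated)
Conditions: (CF3CO)2O (1.1 equiv), CH2Cl2 (0.02 M), 0 °C to rt
Reagents that add atoms: trifluoroacetic anhydride, O=C(OC(=O)C(F)(F)F)C(F)(F)F (its CF3CO group stays only in 11)
Why: Intramolecular Friedel–Crafts acylation (7-exo-trig) through the mixed trifluoroacetic anhydride: the two free ring positions are equivalent and each is activated by an ortho ether oxygen, an ortho methoxy and a para methoxy group, so one regioisomer should form without a strong Lewis acid that could ionise the benzylic ether.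

**Step 7**
Reactants: 12 (2S)-6,7,8-trimethoxy-2-phenyl-3,4-dihydro-1-benzoxepin-5(2H)-one
Product: 14 (2S)-6-hydroxy-7,8-dimethoxy-2-phenyl-3,4-dihydro-1-benzoxepin-5(2H)-one, via dichloroboron phenolate 13 (not isolated)
Conditions: BCl3 (1.2 equiv), CH2Cl2, −78 to −20 °C; then H2O
Reagents that add atoms: boron trichloride, ClB(Cl)Cl (its BCl2 group stays only in 13)
Why: Chelation-controlled aryl methyl ether cleavage: BCl3 bridges the ketone oxygen and the neighbouring 6-OMe in a six-membered chelate and chloride removes only that methyl group, the selectivity known from 5-O-demethylation of polymethoxyflavanones, while O1 lies on the far side of the carbonyl group and, unlike in a flavanone, no retro-Michael opening can endanger C2.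

**Step 8**
Reactants: 14 (2S)-6-hydroxy-7,8-dimethoxy-2-phenyl-3,4-dihydro-1-benzoxepin-5(2H)-one
Product: 16 (2S)-4-diazo-6-hydroxy-7,8-dimethoxy-2-phenyl-3,4-dihydro-1-benzoxepin-5(2H)-one, via trifluoroacetyl ketone 15 (not isolated)
Conditions: LiN(SiMe3)2 (2.2 equiv), THF, −78 °C; CF3CO2CH2CF3 (1.3 equiv); aq. HCl work-up; then 4-acetamidobenzenesulfonyl azide, Et3N, H2O (1 equiv), MeCN, rt
Reagents that add atoms: 4-acetamidobenzenesulfonyl azide, CC(=O)Nc1ccc(cc1)S(=O)(=O)N=[N+]=[N-]; 2,2,2-trifluoroethyl trifluoroacetate, O=C(OCC(F)(F)F)C(F)(F)F (its CF3CO group stays only in 15)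
Why: Detrifluoroacetylative Regitz diazo transfer: the phenoxide–enolate dianion is C-acylated at C4 by the trifluoroacetate ester, and the activated 1,3-dicarbonyl compound 15 takes up N2 from the sulfonyl azide with loss of the trifluoroacetyl group, whereas C2, which is γ to the ketone, cannot be lost by elimination or enolisation.

**Step 9**
Reactants: 16 (2S)-4-diazo-6-hydroxy-7,8-dimethoxy-2-phenyl-3,4-dihydro-1-benzoxepin-5(2H)-one; 6 (2S,4R)-5,6,7-trimethoxy-2-phenylchroman-4-ol
Product: 20 beilschmieflavonoid B, via ketene 17 (not isolated), via peri-lactone 18 (not isolated), via o-quinone methide 19 (not isolated)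
Conditions: 16 (5 mM), 6 (3 equiv), MeCN, 4 Å MS, Ar, hν 365 nm, 0 °C; then hν 254 nm (quartz), 0 °C; then dark, rt
Reagents that add atoms: none
Why: Proposed new method: near-UV light expels N2 from the s-Z-locked cyclic diazoketone 16 with concerted 1,2-shift of aryl carbon C5a from the carbonyl carbon to the diazo carbon (photo-Wolff ring contraction, seven-membered oxepinone to six-membered ring C), the peri O5–H adds to the sp carbon of ketene 17 to give lactone 18, 254 nm light then expels that same carbon as CO, and the resulting o-quinone methide 19 takes up the O–H of 6 at C4. The closest known reaction types are the photo-Wolff contraction of 2-diazo-1-benzosuberones and 2-diazo-1-tetralones, the capture of o-hydroxyaryl ketenes as benzofuran-2(3H)-ones, and the photodecarbonylation of benzofuran-2(3H)-ones to o-quinone methides that add alcohols; new are their telescoping in one flask and the use of a hindered secondary alcohol. Ring C is closed by the aryl shift itself, so no cyclisation mode applies, and the temporary five-membered lactone closes by 5-exo attack of O5 on the ketene carbonyl carbon and is opened again when CO leaves. The only new stereocentre, C4, should be set as R by C2: with the 2-phenyl group equatorial on the half-chair of 19 the alcohol adds along the pseudo-axial trajectory on the face of H2 (torsionally favoured, only H2 as 1,3-diaxial partner), and an equatorial OR would clash with O5, so kinetic and thermodynamic control both point to 2,4-trans, while C2, C2' and C4' are not touched. The step needs Wolff shift over carbene O–H insertion (secured by the s-Z geometry and direct metal-free excitation), internal over external capture of the ketene (peri five-membered closure against a dilute hindered alcohol), and O- over C-alkylation of 19 by the electron-rich rings (neutral aprotic medium without acid); the 1,5-H shift that destroys alkyl o-quinone methides is impossible here because ring C holds C3 anti to O5.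

**Compound list**
1 | 3,4,5-trimethoxyphenol | COc1cc(O)cc(OC)c1OC | starting material
2 | (1R)-1-phenylbut-3-en-1-ol | C=CC[C@@H](O)c1ccccc1 | starting material
3 | 5-{[(1S)-1-phenylbut-3-en-1-yl]oxy}-1,2,3-trimethoxybenzene | C=CC[C@H](Oc1cc(OC)c(OC)c(OC)c1)c1ccccc1 | intermediate
4 | (4S)-4-phenyl-4-(3,4,5-trimethoxyphenoxy)butane-1,2-diol (both C2 epimers) | OCC(O)C[C@H](Oc1cc(OC)c(OC)c(OC)c1)c1ccccc1 | intermediate
5 | (3S)-3-phenyl-3-(3,4,5-trimethoxyphenoxy)propanal | O=CC[C@H](Oc1cc(OC)c(OC)c(OC)c1)c1ccccc1 | intermediate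
6 | (2S,4R)-5,6,7-trimethoxy-2-phenylchroman-4-ol (2,4-trans) | O[C@@H]1C[C@@H](c2ccccc2)Oc2cc(OC)c(OC)c(OC)c21 | intermediate
7 | 9-[(4S)-4-phenyl-4-(3,4,5-trimethoxyphenoxy)butyl]-9-borabicyclo[3.3.1]nonane | B1(CCC[C@H](Oc2cc(OC)c(OC)c(OC)c2)c2ccccc2)C2CCCC1CCC2 | intermediate
8 | (4S)-4-phenyl-4-(3,4,5-trimethoxyphenoxy)butan-1-ol | OCCC[C@H](Oc1cc(OC)c(OC)c(OC)c1)c1ccccc1 | intermediate
9 | (4S)-4-phenyl-4-(3,4,5-trimethoxyphenoxy)butanal | O=CCC[C@H](Oc1cc(OC)c(OC)c(OC)c1)c1ccccc1 | intermediate
10 | (4S)-4-phenyl-4-(3,4,5-trimethoxyphenoxy)butanoic acid | OC(=O)CC[C@H](Oc1cc(OC)c(OC)c(OC)c1)c1ccccc1 | intermediate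
11 | (4S)-4-phenyl-4-(3,4,5-trimethoxyphenoxy)butanoic trifluoroacetic anhydride | FC(F)(F)C(=O)OC(=O)CC[C@H](Oc1cc(OC)c(OC)c(OC)c1)c1ccccc1 | intermediate
12 | (2S)-6,7,8-trimethoxy-2-phenyl-3,4-dihydro-1-benzoxepin-5(2H)-one | O=C1CC[C@@H](c2ccccc2)Oc2cc(OC)c(OC)c(OC)c12 | intermediate
13 | dichloroboron 6-phenolate of 14 (boron also bound to the ketone oxygen) | O=C1CC[C@@H](c2ccccc2)Oc2cc(OC)c(OC)c(OB(Cl)Cl)c12 | intermediate
14 | (2S)-6-hydroxy-7,8-dimethoxy-2-phenyl-3,4-dihydro-1-benzoxepin-5(2H)-one | O=C1CC[C@@H](c2ccccc2)Oc2cc(OC)c(OC)c(O)c12 | intermediate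
15 | (2S)-6-hydroxy-7,8-dimethoxy-2-phenyl-4-(trifluoroacetyl)-3,4-dihydro-1-benzoxepin-5(2H)-one (C4 enolisable) | O=C1C(C(=O)C(F)(F)F)C[C@@H](c2ccccc2)Oc2cc(OC)c(OC)c(O)c12 | intermediate
16 | (2S)-4-diazo-6-hydroxy-7,8-dimethoxy-2-phenyl-3,4-dihydro-1-benzoxepin-5(2H)-one | O=C1C(=[N+]=[N-])C[C@@H](c2ccccc2)Oc2cc(OC)c(OC)c(O)c12 | intermediate
17 | [(2S)-5-hydroxy-6,7-dimethoxy-2-phenyl-2,3-dihydro-4H-chromen-4-ylidene]methanone (ketene on C4) | O=C=C1C[C@@H](c2ccccc2)Oc2cc(OC)c(OC)c(O)c12 | intermediate
18 | peri-lactone of (2S)-5-hydroxy-6,7-dimethoxy-2-phenylchroman-4-carboxylic acid (five-membered ring O5–CO–C4–C4a–C5, both C4 epimers) | O=C1Oc2c(OC)c(OC)cc3O[C@H](c4ccccc4)CC1c23 | intermediate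
19 | (2S)-6,7-dimethoxy-2-phenyl-2,3-dihydro-5H-chromen-5-one (o-quinone methide C5(=O)–C4a=C4) | O=C1C(OC)=C(OC)C=C2O[C@H](c3ccccc3)CC=C12 | intermediate
20 | beilschmieflavonoid B, (2S,4R)-6,7-dimethoxy-2-phenyl-4-{[(2S,4R)-5,6,7-trimethoxy-2-phenylchroman-4-yl]oxy}chroman-5-ol | COc1cc2c(c(O)c1OC)[C@H](O[C@@H]1C[C@@H](c3ccccc3)Oc3cc(OC)c(OC)c(OC)c31)C[C@@H](c1ccccc1)O2 | target

**Step count:** 9 steps in total. The longest linear sequence has 7 steps (1, 4, 5, 6, 7, 8, 9).

**Steps most likely to fail**

**Step 9**
- What may go wrong: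
  - Proton transfer within the o-hydroxyaryl ketone may deactivate the excited diazoketone.
  - The carbene may insert into O5–H.
  - The benzylic O1–C2 and O1'–C2' bonds may be cleaved by light during long exposure at 254 nm, with loss of configuration.
  - The donor-stabilised quinone methide may be captured too slowly by the hindered alcohol.
- The fallback uses known chemistry and sets out from 16.
  - Only the 365 nm stage is run (or 16 is heated in toluene), and lactone 18 is isolated.
  - LiOH in THF–H2O opens it to (2S)-5-hydroxy-6,7-dimethoxy-2-phenylchroman-4-carboxylic acid F1. F1 is kept as its salt because the free acid closes back to 18.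
  - A Hofer–Moest anodic decarboxylation of F1 then generates the same C4 electrophile without light and comes back to the route at 20. It uses graphite electrodes, 2,4,6-collidine, nBu4NPF6, 3 Å sieves, CH2Cl2 and 6 (3 equiv).

**Step 3**
- What may go wrong:
  - The aldehyde may lose the aryloxide by β-elimination.
  - The product may ionise further, leading to self-etherification or C-alkylation of a second ring.
  - Equilibration to the trans isomer may stay incomplete.
- The fallback replaces equilibrium control by reagent control and sets out from 5.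
  - Pinnick oxidation (NaClO2, NaH2PO4, 2-methylbut-2-ene) gives (3S)-3-phenyl-3-(3,4,5-trimethoxyphenoxy)propanoic acid F2.
  - Friedel–Crafts acylation with (CF3CO)2O closes (2S)-5,6,7-trimethoxy-2-phenylchroman-4-one F3.
  - NaBH4 delivers hydride axially to give (2S,4S)-5,6,7-trimethoxy-2-phenylchroman-4-ol F4 (2,4-cis).
  - Mitsunobu inversion with 4-nitrobenzoic acid gives (2S,4R)-5,6,7-trimethoxy-2-phenylchroman-4-yl 4-nitrobenzoate F5.
  - K2CO3 in MeOH comes back to the route at 6.

**Step 6**
- What may go wrong:
  - Acid may ionise the benzylic C–O bond, with loss of configuration or of the ether.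
  - The ring may be trifluoroacetylated.
  - The seven-membered closure may be slow enough to let intermolecular acylation compete.
- The fallback is anionic instead of cationic and sets out from 10.
  - NBS in MeCN brominates one of the two equivalent ring positions to give (4S)-4-(2-bromo-3,4,5-trimethoxyphenoxy)-4-phenylbutanoic acid F6.
  - EDC and MeNHOMe·HCl give (4S)-4-(2-bromo-3,4,5-trimethoxyphenoxy)-N-methoxy-N-methyl-4-phenylbutanamide F7.
  - A Parham cyclisation (t-BuLi, THF, −78 °C: bromine–lithium exchange, then attack on the amide) comes back to the route at 12.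

**Further compounds**
F1 | step 9 | (2S)-5-hydroxy-6,7-dimethoxy-2-phenylchroman-4-carboxylic acid (both C4 epimers) | OC(=O)C1C[C@@H](c2ccccc2)Oc2cc(OC)c(OC)c(O)c12
F2 | step 3 | (3S)-3-phenyl-3-(3,4,5-trimethoxyphenoxy)propanoic acid | OC(=O)C[C@H](Oc1cc(OC)c(OC)c(OC)c1)c1ccccc1
F3 | step 3 | (2S)-5,6,7-trimethoxy-2-phenylchroman-4-one | O=C1C[C@@H](c2ccccc2)Oc2cc(OC)c(OC)c(OC)c12
F4 | step 3 | (2S,4S)-5,6,7-trimethoxy-2-phenylchroman-4-ol | O[C@H]1C[C@@H](c2ccccc2)Oc2cc(OC)c(OC)c(OC)c21
F5 | step 3 | (2S,4R)-5,6,7-trimethoxy-2-phenylchroman-4-yl 4-nitrobenzoate | O=C(O[C@@H]1C[C@@H](c2ccccc2)Oc2cc(OC)c(OC)c(OC)c21)c1ccc(cc1)[N+](=O)[O-]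
F6 | step 6 | (4S)-4-(2-bromo-3,4,5-trimethoxyphenoxy)-4-phenylbutanoic acid | OC(=O)CC[C@H](Oc1cc(OC)c(OC)c(OC)c1Br)c1ccccc1
F7 | step 6 | (4S)-4-(2-bromo-3,4,5-trimethoxyphenoxy)-N-methoxy-N-methyl-4-phenylbutanamide | CON(C)C(=O)CC[C@H](Oc1cc(OC)c(OC)c(OC)c1Br)c1ccccc1
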